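Over 40 h a small charge of L has to carry D through to Q, while its working form J also drains away into J2.

    L + E ⇌ J + Z (K1 = 0.682, k1 = 2420 M⁻¹ h⁻¹)
    D + J → Q + L (k2 = 1630 M⁻¹ h⁻¹)
    2 J → J2 (k3 = 1310 M⁻¹ h⁻¹)
    X ⇌ Q, rate k4*(cs4 - [Q]) while solid is left; crystals form when [Q] > cs4 (cs4 = 32 mM, k4 = 9.63 h⁻¹)

D 33 mM; E 34.6 mM; L 0.33 mM; time 40 h; volume of the second phase over the first 0.25

- Thursday's: doubling the dissolution coefficient of step 4, all else as stated
- Friday's: doubling the solubility in step 4, all else as stated
- Wednesday's: doubling the amount of E, all else as stated

- for Q the X are counted in
- a doubled species enters its step squared and goes two at a time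
- in the second phase: E, Z; everything else is in the first
- charges count per volume of the first phase; a concentration in a rate is the amount of a species over the volume of its own phase; every rate counts per litre of the first phase
- as a solid, counted per litre of solution: X
- run time (flask): 40 h

1. Q and X together at 40 h, in percent of the D charged
2. concentration of Q in solution at 20 h, in percent of saturation
3. the change that raises the amount of Q and X together at 40 h, in percent of the D charged most ("none" if none brings more than 2 percentage points) (Thursday's / Friday's / Wednesday's / none)
4. amount of Q and X together at 40 h, in percent of the D charged, after Wednesday's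

Minutes of the meeting on this flask. I opened by taking J as made as fast as it goes, so that the share w of the live catalyst (L plus J) standing as J is the pseudo-first-order rate of L with E over the sum of that rate, the way back through Z and the way on through D, with [E] and [Z] read in the small phase at 4.00 times their charge. Since J goes to J2 and to Q side by side, I said that each mM of Q costs the live catalyst a fraction 1.61 times w/[D], and that neither term holds the charge of L.

A colleague objected that no mean could stand for a w falling from 86.2% at the start to 20.7% at [D] = 8.25 mM. I answered that [D] falls with it, for w/[D] reads 0.0261 mM⁻¹ at the start, 0.0243 mM⁻¹ at [D] = 16.5 mM and 0.0251 mM⁻¹ at 8.25 mM, so the mean 0.0252 mM⁻¹ errs by 3.65% at most among these points. The toll, the fraction of live catalyst lost to J2 per mM of Q made, is therefore 0.0405 mM⁻¹.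

The chair asked for a time. With w proportional to [D], the slope of 1/[D] is k2 times that mean times the live catalyst, so the line bends down as the live catalyst falls exponentially in [Q], and taking one slope for the whole curve, with the exponential read at twice the final [D], I found that [D] = 4.12 mM takes 42.6 h, longer than the time allowed. So I committed to just under 87.5%, with [Q] near 28.9 mM, less than 32 mM, so I expected no crystals and voted for Wednesday's, which raises w.

The forecast gave 87.4% (85.5% to 89.5%), 81.9% (79.5% to 84.5%), Wednesday's and 91.2% (89% to 93.5%), holding that “no crystals form”.

The simulation gives 87.5%, 82.0%, Wednesday's with a gain of 4 percentage points, and 91.5%. In this flask half of the turnover of D + J was done by 2.55 h, and J2 held 49.7% of the catalyst at 4.00 h; from then to 40.0 h the round crept on, with J down to 3.59% and X at 0%. The toll on 87.5% leaves 31.1% of the charge live, and L plus J stand at 31.9%.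

In the neighbour with 0.82 mM of L, the toll leaves 28.6% live at [D] = 2.06 mM, which takes 43.5 h, so the reckoning says just under 93.8%. That neighbour gave 94.1%, with L plus J at 29.8%.

The numbers of this flask stand for no real mixture; the flask was simulated.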